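**Retrosynthetic overview**

1. Feature: in ring B (the pyranone ring) O1 and C4 sit on the neighbouring benzo carbons C8a and C4a, which is the pattern of a quinoketene, while C2 (oxygen-bearing) and C3 (carrying C1' of the chain) form a two-carbon unit at the oxidation level of a 1-alkoxyalkyne.
2. 16 ⇐ 15 ⇐ 14 ⇐ 13: the 4-hydroxycoumarin is unmasked last from a 2-ethoxychromone by hydrolysis at C2, after desilylation and benzoylation of O12'; the ethoxy group keeps O4/O2 masked during benzoylation.
3. 13 ⇐ 11 + 10: ring B is cut at O1–C2 and C3–C4, a hetero-[4+2] addition of quinoketene 12 (from benzodioxinone 11 by light-driven loss of acetone) to ynol ether 10.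
4. 10 ⇐ 7 + 8 (alkylation of lithium ethoxyacetylide); 7 ⇐ farnesol 1 by acetylation, oxidation at C12, silylation, deacetylation and bromination.
5. Ring order: ring A is bought inside 11; ring B is the only ring made (step 7).

Key step: step 7

Remark: ethoxyacetylene is handled as its commercial solution in hexanes, and the acetonide of salicylic acid is taken as a purchased compound.

**Route**

Step 1
Reactants: 1 (2E,6E)-farnesol
Product: 2 (2E,6E)-farnesyl acetate
Conditions: Ac2O, pyridine, DMAP (cat.), CH2Cl2, 0 °C to rt
Reagents that add atoms: acetic anhydride, CC(=O)OC(C)=O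
Why: DMAP-catalysed acylation of a primary allylic alcohol masks O1 and deactivates the C2=C3 alkene towards the oxidation that follows.

Step 2
Reactants: 2 (2E,6E)-farnesyl acetate
Product: 3 (2E,6E,10E)-12-hydroxy-3,7,11-trimethyldodeca-2,6,10-trienyl acetate
Conditions: SeO2 (cat.), t-BuOOH, salicylic acid (cat.), CH2Cl2, 0 °C to rt, stopped before over-oxidation
Reagents that add atoms: tert-butyl hydroperoxide, CC(C)(C)OO (net source of the new oxygen; SeO2 is the carrier)
Why: Sharpless SeO2/t-BuOOH allylic oxidation (ene reaction, then [2,3]-sigmatropic shift) attacks the terminal, most electron-rich and least hindered isopropylidene group at its E methyl, so the 10E primary allylic alcohol should be the main product.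

Step 3
Reactants: 3 (2E,6E,10E)-12-hydroxy-3,7,11-trimethyldodeca-2,6,10-trienyl acetate
Product: 4 (2E,6E,10E)-12-(tert-butyldimethylsilyloxy)-3,7,11-trimethyldodeca-2,6,10-trienyl acetate
Conditions: TBSCl, imidazole, DMF, rt
Reagents that add atoms: tert-butyldimethylsilyl chloride, CC(C)(C)[Si](C)(C)Cl
Why: Standard imidazole-mediated silylation of a primary alcohol gives an ether that survives base, acetylide and the photochemical step.

Step 4
Reactants: 4 (2E,6E,10E)-12-(tert-butyldimethylsilyloxy)-3,7,11-trimethyldodeca-2,6,10-trienyl acetate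
Product: 5 (2E,6E,10E)-12-(tert-butyldimethylsilyloxy)-3,7,11-trimethyldodeca-2,6,10-trien-1-ol
Conditions: K2CO3 (0.2 equiv), MeOH, rt
Reagents that add atoms: none
Why: Base-catalysed transesterification with methanol removes the acetate, while the primary silyl ether is stable to carbonate in methanol.

Step 5
Reactants: 5 (2E,6E,10E)-12-(tert-butyldimethylsilyloxy)-3,7,11-trimethyldodeca-2,6,10-trien-1-ol
Product: 7 tert-butyl{[(2E,6E,10E)-12-bromo-2,6,10-trimethyldodeca-2,6,10-trienyl]oxy}dimethylsilane, via allylic mesylate 6 (not isolated)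
Conditions: MsCl, Et3N, THF, −45 °C; then LiBr, THF, −45 to 0 °C; cold aqueous work-up, used crude
Reagents that add atoms: lithium bromide, [Li+].[Br-]; methanesulfonyl chloride, CS(=O)(=O)Cl (its atoms stay only in intermediate 6)
Why: Mesylation followed by SN2 displacement with bromide at low temperature is the usual acid-free way to farnesyl-type bromides and should leave the alkene geometry and the silyl ether untouched.

Step 6
Reactants: 7 tert-butyl{[(2E,6E,10E)-12-bromo-2,6,10-trimethyldodeca-2,6,10-trienyl]oxy}dimethylsilane; 8 ethoxyacetylene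
Product: 10 tert-butyl{[(2E,6E,10E)-14-ethoxy-2,6,10-trimethyltetradeca-2,6,10-trien-13-ynyl]oxy}dimethylsilane, via lithium ethoxyacetylide 9 (not isolated)
Conditions: 8, n-BuLi, THF, −78 °C; then 7, HMPA (or DMPU), −78 °C to rt; aq. NaHCO3 work-up, chromatography on Et3N-deactivated silica
Reagents that add atoms: none
Why: SN2 alkylation of a lithium alkoxyacetylide by a primary allylic bromide in THF with a dipolar cosolvent should occur at the unhindered CH2 and not at the fully substituted allyl terminus.

Step 7
Reactants: 10 tert-butyl{[(2E,6E,10E)-14-ethoxy-2,6,10-trimethyltetradeca-2,6,10-trien-13-ynyl]oxy}dimethylsilane; 11 2,2-dimethyl-4H-1,3-benzodioxin-4-one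
Product: 13 3-[(2E,6E,10E)-12-(tert-butyldimethylsilyloxy)-3,7,11-trimethyldodeca-2,6,10-trienyl]-2-ethoxy-4H-chromen-4-one, via quinoketene 12 (not isolated)
Conditions: hν (300 nm lamps, thin-film flow coil or Pyrex vessel), 11 (3 equiv), dry degassed CH2Cl2, 4 Å MS, rt, stopped when 10 is consumed
Reagents that add atoms: none
Why: Proposed new method: excitation of 11 near 300 nm should trigger retro-[4+2] loss of acetone to quinoketene 12, whose O=C8a–C4a=C4 unit is an electron-poor 1-oxadiene; the alkyne carbon of 10 remote from oxygen attacks the ketene carbon C4 and the ring oxygen then closes on the ethoxy-bearing carbon, a polar, asynchronous hetero-[4+2] that restores the aromaticity of ring A. The closest known reaction types are the photochemical generation of quinoketenes from benzodioxinones with capture by alcohols, and the [4+2] additions of acylketenes to alkoxyalkynes, ynamines and enol ethers that give 4-pyranones; the pairing of a photogenerated quinoketene with an ynol ether has not been shown. Ring B closes as a six-membered ring by this intermolecular cycloaddition, C3–C4 first and O1–C2 second, by collapse of the acylphenoxide oxygen onto the alkoxy-stabilised cationic carbon. No stereocenter is formed, and the three E alkenes and the silyl ether are not chromophores at this wavelength. The step needs regioselectivity and a [4+2] rather than a [2+2] course: the first follows from the matched polarisation (electrophilic ketene carbon, nucleophilic carbon beta to the ethoxy oxygen), so the chain can only end on C3, and the second from the aromatisation that only closure through oxygen delivers. An excess of cheap 11 and dry, acid-free conditions are chosen so that dimerisation or hydrolysis of 12 does not use up 10.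

Step 8
Reactants: 13 3-[(2E,6E,10E)-12-(tert-butyldimethylsilyloxy)-3,7,11-trimethyldodeca-2,6,10-trienyl]-2-ethoxy-4H-chromen-4-one
Product: 14 2-ethoxy-3-[(2E,6E,10E)-12-hydroxy-3,7,11-trimethyldodeca-2,6,10-trienyl]-4H-chromen-4-one
Conditions: Bu4NF, AcOH (1 equiv each), THF, 0 °C to rt
Reagents that add atoms: none
Why: Fluoride-mediated desilylation of a primary silyl ether; buffering with acetic acid keeps the medium from attacking C2 of the vinylogous carbonate.

Step 9
Reactants: 14 2-ethoxy-3-[(2E,6E,10E)-12-hydroxy-3,7,11-trimethyldodeca-2,6,10-trienyl]-4H-chromen-4-one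
Product: 15 (2E,6E,10E)-12-(2-ethoxy-4-oxo-4H-chromen-3-yl)-2,6,10-trimethyldodeca-2,6,10-trienyl benzoate
Conditions: BzCl, pyridine, DMAP (cat.), CH2Cl2, 0 °C
Reagents that add atoms: benzoyl chloride, O=C(Cl)c1ccccc1
Why: DMAP-catalysed acylation of the only free hydroxyl; the coumarin oxygens are still locked in the 2-ethoxychromone, so no selectivity problem arises.

Step 10
Reactants: 15 (2E,6E,10E)-12-(2-ethoxy-4-oxo-4H-chromen-3-yl)-2,6,10-trimethyldodeca-2,6,10-trienyl benzoate
Product: 16 (2E,6E,10E)-12-(4-hydroxy-2-oxo-2H-chromen-3-yl)-2,6,10-trimethyldodeca-2,6,10-trienyl benzoate (E-omega-benzoyloxyferulenol)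
Conditions: 1 M aq. HCl, THF, rt
Reagents that add atoms: water, O
Why: Acid-catalysed hydrolysis of the cyclic vinylogous carbonate (protonation at the C4 carbonyl, addition of water at C2, loss of ethanol) should give the 4-hydroxycoumarin tautomer, and dilute acid at room temperature should spare the trisubstituted alkenes and the allylic benzoate.

**Compound list**

1 | (2E,6E)-farnesol | CC(C)=CCC/C(C)=C/CC/C(C)=C/CO | starting material
2 | (2E,6E)-farnesyl acetate | CC(=O)OC/C=C(\C)CC/C=C(\C)CCC=C(C)C | intermediate
3 | (2E,6E,10E)-12-hydroxy-3,7,11-trimethyldodeca-2,6,10-trienyl acetate | CC(=O)OC/C=C(\C)CC/C=C(\C)CC/C=C(\C)CO | intermediate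
4 | (2E,6E,10E)-12-(tert-butyldimethylsilyloxy)-3,7,11-trimethyldodeca-2,6,10-trienyl acetate | CC(=O)OC/C=C(\C)CC/C=C(\C)CC/C=C(\C)CO[Si](C)(C)C(C)(C)C | intermediate
5 | (2E,6E,10E)-12-(tert-butyldimethylsilyloxy)-3,7,11-trimethyldodeca-2,6,10-trien-1-ol | OC/C=C(\C)CC/C=C(\C)CC/C=C(\C)CO[Si](C)(C)C(C)(C)C | intermediate
6 | (2E,6E,10E)-12-(tert-butyldimethylsilyloxy)-3,7,11-trimethyldodeca-2,6,10-trienyl methanesulfonate | CS(=O)(=O)OC/C=C(\C)CC/C=C(\C)CC/C=C(\C)CO[Si](C)(C)C(C)(C)C | intermediate
7 | tert-butyl{[(2E,6E,10E)-12-bromo-2,6,10-trimethyldodeca-2,6,10-trienyl]oxy}dimethylsilane | BrC/C=C(\C)CC/C=C(\C)CC/C=C(\C)CO[Si](C)(C)C(C)(C)C | intermediate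
8 | ethoxyacetylene | CCOC#C | starting material
9 | lithium ethoxyacetylide | CCOC#C[Li] | intermediate
10 | tert-butyl{[(2E,6E,10E)-14-ethoxy-2,6,10-trimethyltetradeca-2,6,10-trien-13-ynyl]oxy}dimethylsilane | CCOC#CC/C=C(\C)CC/C=C(\C)CC/C=C(\C)CO[Si](C)(C)C(C)(C)C | intermediate
11 | 2,2-dimethyl-4H-1,3-benzodioxin-4-one | CC1(C)OC(=O)c2ccccc2O1 | starting material
12 | 6-(oxomethylidene)cyclohexa-2,4-dien-1-one (quinoketene) | O=C=C1C=CC=CC1=O | intermediate
13 | 3-[(2E,6E,10E)-12-(tert-butyldimethylsilyloxy)-3,7,11-trimethyldodeca-2,6,10-trienyl]-2-ethoxy-4H-chromen-4-one | CCOc1oc2ccccc2c(=O)c1C/C=C(\C)CC/C=C(\C)CC/C=C(\C)CO[Si](C)(C)C(C)(C)C | intermediate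
14 | 2-ethoxy-3-[(2E,6E,10E)-12-hydroxy-3,7,11-trimethyldodeca-2,6,10-trienyl]-4H-chromen-4-one | CCOc1oc2ccccc2c(=O)c1C/C=C(\C)CC/C=C(\C)CC/C=C(\C)CO | intermediate
15 | (2E,6E,10E)-12-(2-ethoxy-4-oxo-4H-chromen-3-yl)-2,6,10-trimethyldodeca-2,6,10-trienyl benzoate | CCOc1oc2ccccc2c(=O)c1C/C=C(\C)CC/C=C(\C)CC/C=C(\C)COC(=O)c1ccccc1 | intermediate
16 | (2E,6E,10E)-12-(4-hydroxy-2-oxo-2H-chromen-3-yl)-2,6,10-trimethyldodeca-2,6,10-trienyl benzoate (E-omega-benzoyloxyferulenol) | O=c1oc2ccccc2c(O)c1C/C=C(\C)CC/C=C(\C)CC/C=C(\C)COC(=O)c1ccccc1 | target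

**Step count and risk**

Total step count: 10. Longest linear sequence: 10 steps (1 to 16); 8 and 11 enter as purchased materials.

Steps most likely to fail:

Step 7 (the proposed method). The quinoketene may be lost by recombination with acetone, dimerisation or capture by traces of water faster than the ynol ether intercepts it. The zwitterion may also close in a [2+2] sense, and continued irradiation may degrade the chromone product or scramble alkene geometry by energy transfer. Fallback by known chemistry, setting out from 10 and coming back at 16: 10 is added slowly to methyl salicylate (5 equiv) in xylene at 130 °C. The 1-ethoxyalkyne loses ethylene by retro-ene reaction to the ketene (4E,8E,12E)-14-(tert-butyldimethylsilyloxy)-5,9,13-trimethyltetradeca-1,4,8,12-tetraen-1-one F1, which acylates the phenol to the aryl ester methyl 2-{[(4E,8E,12E)-14-(tert-butyldimethylsilyloxy)-5,9,13-trimethyltetradeca-4,8,12-trienoyl]oxy}benzoate F2. HF·pyridine in THF at 0 °C removes the silyl group to give the hydroxy aryl ester F3, and BzCl/pyridine gives the benzoate aryl ester F4. LiN(SiMe3)2 (2.2 equiv, THF, −78 to 0 °C) then brings about the intramolecular Claisen (Dieckmann-type) condensation of the ester enolate onto the neighbouring methyl ester. This closes ring B with loss of methanol and should give 16 after acidic work-up.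

Step 6. The acetylide may attack the tertiary allyl terminus, may act as a base and isomerise the skipped enyne to an allene or conjugated enyne, or the crude allylic bromide may decompose before it couples. Fallback, setting out from 7 and 8 and coming back at 10: lithium ethoxyacetylide 9 (from 8 and n-BuLi) is quenched with Bu3SnCl to give tributyl(ethoxyethynyl)stannane F5. F5 is joined to 7 by Stille coupling (Pd(PPh3)4, a zerovalent palladium catalyst, THF, 50 °C). The alkynyl group is transferred to the primary terminus of the allylpalladium intermediate under neutral conditions to give 10.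

Step 10. Under aqueous acid the freed 4-hydroxyl may add to the protonated C2'=C3' alkene (cyclisation towards a pyranocoumarin), or hydrolysis may stall and need forcing conditions that the polyene does not tolerate. Fallback, setting out from 14 and coming back at 16: LiOH in aqueous THF at rt attacks C2 of the vinylogous carbonate by addition-elimination with loss of ethoxide, conditions to which the alkenes are inert. This should give the diol 4-hydroxy-3-[(2E,6E,10E)-12-hydroxy-3,7,11-trimethyldodeca-2,6,10-trienyl]-2H-chromen-2-one F6. Excess BzCl/pyridine gives the bis-benzoate F7. Its enol benzoate at O4, a vinylogous mixed anhydride, is then cleaved selectively by aminolysis with morpholine (1 equiv, CH2Cl2, 0 °C), leaving the allylic benzoate and giving 16.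

**Further compounds**

F1 | step 7 | (4E,8E,12E)-14-(tert-butyldimethylsilyloxy)-5,9,13-trimethyltetradeca-1,4,8,12-tetraen-1-one | O=C=CC/C=C(\C)CC/C=C(\C)CC/C=C(\C)CO[Si](C)(C)C(C)(C)C
F2 | step 7 | methyl 2-{[(4E,8E,12E)-14-(tert-butyldimethylsilyloxy)-5,9,13-trimethyltetradeca-4,8,12-trienoyl]oxy}benzoate | COC(=O)c1ccccc1OC(=O)CC/C=C(\C)CC/C=C(\C)CC/C=C(\C)CO[Si](C)(C)C(C)(C)C
F3 | step 7 | methyl 2-{[(4E,8E,12E)-14-hydroxy-5,9,13-trimethyltetradeca-4,8,12-trienoyl]oxy}benzoate | COC(=O)c1ccccc1OC(=O)CC/C=C(\C)CC/C=C(\C)CC/C=C(\C)CO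
F4 | step 7 | methyl 2-{[(4E,8E,12E)-14-(benzoyloxy)-5,9,13-trimethyltetradeca-4,8,12-trienoyl]oxy}benzoate | COC(=O)c1ccccc1OC(=O)CC/C=C(\C)CC/C=C(\C)CC/C=C(\C)COC(=O)c1ccccc1
F5 | step 6 | tributyl(ethoxyethynyl)stannane | CCCC[Sn](CCCC)(CCCC)C#COCC
F6 | step 10 | 4-hydroxy-3-[(2E,6E,10E)-12-hydroxy-3,7,11-trimethyldodeca-2,6,10-trienyl]-2H-chromen-2-one | O=c1oc2ccccc2c(O)c1C/C=C(\C)CC/C=C(\C)CC/C=C(\C)CO
F7 | step 10 | (2E,6E,10E)-12-[4-(benzoyloxy)-2-oxo-2H-chromen-3-yl]-2,6,10-trimethyldodeca-2,6,10-trienyl benzoate | O=c1oc2ccccc2c(OC(=O)c2ccccc2)c1C/C=C(\C)CC/C=C(\C)CC/C=C(\C)COC(=O)c1ccccc1
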